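## Retrosynthetic overview

1. Target 16 ⇒ triol 14: the tetrahydrofuran C2–O bond is made last by acid-promoted 5-exo etherification through a benzylic cation, which sets C2 trans to C3.
2. Triol 14 ⇒ trans-lactone 13 by LiAlH4 reduction; the trans lactone maps onto the 3,4-cis pattern of the tetrahydrofuran.
3. Lactone 13 ⇒ key C–C bond (future C2–C3) by intermolecular aldol addition of the lithium enolate of (S)-lactone 10 to 3,4,5-trimethoxybenzaldehyde 11, which sets C3.
4. Lactone 10 ⇒ Evans alkylation of imide 4 with tert-butyl bromoacetate 5 (sets C4), LiBH4 removal of the auxiliary, acid lactonisation; 4 comes from acid 1 and (R)-oxazolidinone 2.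
5. Ring order: γ-butyrolactone (step 4, temporary) → opened (step 6) → tetrahydrofuran (step 7).

Assumption: the carbinol carbon of 13 and 14 forms as a mixture of epimers and is written without a descriptor; both are carried on because step 7 erases and re-sets that centre.

## Route

Step 1
Reactants: 1 3-(3,4-dimethoxyphenyl)propanoic acid; 2 (R)-4-benzyl-1,3-oxazolidin-2-one
Product: 4 (R)-4-benzyl-3-[3-(3,4-dimethoxyphenyl)propanoyl]-1,3-oxazolidin-2-one, via mixed pivalic anhydride 3 (not isolated)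
Conditions: PivCl, Et3N, THF, −20 °C; then 2, LiCl, −20 °C → rt
Reagents that add atoms: none
Why: N-acylation of the oxazolidinone through a mixed anhydride, with attack at the less hindered carbonyl and no strong base, so the auxiliary stereocentre is untouched.

Step 2
Reactants: 4 (R)-4-benzyl-3-[3-(3,4-dimethoxyphenyl)propanoyl]-1,3-oxazolidin-2-one; 5 tert-butyl bromoacetate
Product: 7 tert-butyl (3S)-4-[(4R)-4-benzyl-2-oxo-1,3-oxazolidin-3-yl]-3-(3,4-dimethoxybenzyl)-4-oxobutanoate, via sodium Z-enolate 6 (not isolated)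
Conditions: NaHMDS (1.1 equiv), THF, −78 °C; then 5, −78 → −40 °C
Reagents that add atoms: none
Why: Evans asymmetric alkylation, in which the chelated Z-enolate is alkylated on the face away from the auxiliary benzyl group, setting the (S) centre that becomes C4 of the target (dr typically ≥95:5, minor isomer removed by chromatography).

Step 3
Reactants: 7 tert-butyl (3S)-4-[(4R)-4-benzyl-2-oxo-1,3-oxazolidin-3-yl]-3-(3,4-dimethoxybenzyl)-4-oxobutanoate
Product: 8 tert-butyl (3S)-4-(3,4-dimethoxyphenyl)-3-(hydroxymethyl)butanoate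
Conditions: LiBH4, H2O (1 equiv), THF, 0 °C
Reagents that add atoms: none
Why: Chemoselective reductive cleavage of the N-acyl oxazolidinone, whose exocyclic carbonyl is reduced far faster than the hindered tert-butyl ester, without epimerisation and with release of 2 for recovery.

Step 4
Reactants: 8 tert-butyl (3S)-4-(3,4-dimethoxyphenyl)-3-(hydroxymethyl)butanoate
Product: 10 (4S)-4-(3,4-dimethoxybenzyl)dihydrofuran-2(3H)-one, via hydroxy acid 9 (not isolated)
Conditions: TFA, CH2Cl2, 0 °C → rt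
Reagents that add atoms: none
Why: Acidolysis of the tert-butyl ester (loss of isobutene) followed by spontaneous γ-lactonisation of the hydroxy acid; the stereocentre is not involved.

Step 5
Reactants: 10 (4S)-4-(3,4-dimethoxybenzyl)dihydrofuran-2(3H)-one; 11 3,4,5-trimethoxybenzaldehyde
Product: 13 (3R,4S)-4-(3,4-dimethoxybenzyl)-3-[hydroxy(3,4,5-trimethoxyphenyl)methyl]dihydrofuran-2(3H)-one, via lithium enolate 12 (not isolated)
Conditions: LiHMDS (1.1 equiv), THF, −78 °C; then 11, −78 °C; sat. aq NH4Cl at −78 °C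
Reagents that add atoms: none
Why: Intermolecular aldol addition of a lactone lithium enolate to a non-enolisable aldehyde, which approaches anti to the β-benzyl group so the new α-centre is trans (3R, the future C3); the carbinol epimers need no control.

Step 6
Reactants: 13 (3R,4S)-4-(3,4-dimethoxybenzyl)-3-[hydroxy(3,4,5-trimethoxyphenyl)methyl]dihydrofuran-2(3H)-one
Product: 14 (2S,3S)-2-(3,4-dimethoxybenzyl)-3-[hydroxy(3,4,5-trimethoxyphenyl)methyl]butane-1,4-diol
Conditions: LiAlH4, THF, 0 °C; Fieser work-up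
Reagents that add atoms: none
Why: Hydride reduction of the lactone to the 1,4-diol, fast enough at 0 °C to outrun retro-aldol and touching no stereocentre.

Step 7
Reactants: 14 (2S,3S)-2-(3,4-dimethoxybenzyl)-3-[hydroxy(3,4,5-trimethoxyphenyl)methyl]butane-1,4-diol
Product: 16 [(2R,3S,4S)-4-(3,4-dimethoxybenzyl)-2-(3,4,5-trimethoxyphenyl)tetrahydrofuran-3-yl]methanol, via benzylic cation 15 (not isolated)
Conditions: CSA (0.2 equiv), CH2Cl2, 0 °C → rt, stop at full conversion; Et3N quench
Reagents that add atoms: none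
Why: Acid-catalysed SN1 dehydrative etherification (5-exo), in which both carbinol epimers give the same trimethoxybenzyl cation; it is trapped by the CH2OH on the benzyl-bearing carbon (the other CH2OH could only give an oxetane) with the aryl group trans to the neighbouring CH2OH, the kinetically and thermodynamically preferred 2R arrangement.

## Compound list

1 | 3-(3,4-dimethoxyphenyl)propanoic acid | COc1ccc(CCC(=O)O)cc1OC | starting material
2 | (R)-4-benzyl-1,3-oxazolidin-2-one | O=C1N[C@H](Cc2ccccc2)CO1 | starting material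
3 | 3-(3,4-dimethoxyphenyl)propanoic pivalic anhydride | COc1ccc(CCC(=O)OC(=O)C(C)(C)C)cc1OC | intermediate
4 | (R)-4-benzyl-3-[3-(3,4-dimethoxyphenyl)propanoyl]-1,3-oxazolidin-2-one | COc1ccc(CCC(=O)N2[C@H](Cc3ccccc3)COC2=O)cc1OC | intermediate
5 | tert-butyl bromoacetate | CC(C)(C)OC(=O)CBr | starting material
6 | sodium (Z)-enolate of 4 | COc1ccc(C/C=C(\[O-])N2[C@H](Cc3ccccc3)COC2=O)cc1OC.[Na+] | intermediate
7 | tert-butyl (3S)-4-[(4R)-4-benzyl-2-oxo-1,3-oxazolidin-3-yl]-3-(3,4-dimethoxybenzyl)-4-oxobutanoate | COc1ccc(C[C@@H](CC(=O)OC(C)(C)C)C(=O)N2[C@H](Cc3ccccc3)COC2=O)cc1OC | intermediate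
8 | tert-butyl (3S)-4-(3,4-dimethoxyphenyl)-3-(hydroxymethyl)butanoate | COc1ccc(C[C@@H](CC(=O)OC(C)(C)C)CO)cc1OC | intermediate
9 | (3S)-4-(3,4-dimethoxyphenyl)-3-(hydroxymethyl)butanoic acid | COc1ccc(C[C@@H](CC(=O)O)CO)cc1OC | intermediate
10 | (4S)-4-(3,4-dimethoxybenzyl)dihydrofuran-2(3H)-one | COc1ccc(C[C@@H]2COC(=O)C2)cc1OC | intermediate
11 | 3,4,5-trimethoxybenzaldehyde | COc1cc(C=O)cc(OC)c1OC | starting material
12 | lithium enolate of 10 | COc1ccc(C[C@@H]2COC([O-])=C2)cc1OC.[Li+] | intermediate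
13 | (3R,4S)-4-(3,4-dimethoxybenzyl)-3-[hydroxy(3,4,5-trimethoxyphenyl)methyl]dihydrofuran-2(3H)-one (both carbinol epimers) | COc1ccc(C[C@@H]2COC(=O)[C@H]2C(O)c2cc(OC)c(OC)c(OC)c2)cc1OC | intermediate
14 | (2S,3S)-2-(3,4-dimethoxybenzyl)-3-[hydroxy(3,4,5-trimethoxyphenyl)methyl]butane-1,4-diol (both carbinol epimers) | COc1ccc(C[C@H](CO)[C@@H](CO)C(O)c2cc(OC)c(OC)c(OC)c2)cc1OC | intermediate
15 | (2S,3S)-1,4-dihydroxy-3-(3,4-dimethoxybenzyl)-2-(hydroxymethyl)butyl cation bearing the 3,4,5-trimethoxyphenyl group on the cationic carbon | COc1ccc(C[C@H](CO)[C@@H](CO)[CH+]c2cc(OC)c(OC)c(OC)c2)cc1OC | intermediate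
16 | [(2R,3S,4S)-4-(3,4-dimethoxybenzyl)-2-(3,4,5-trimethoxyphenyl)tetrahydrofuran-3-yl]methanol | COc1ccc(C[C@@H]2CO[C@@H](c3cc(OC)c(OC)c(OC)c3)[C@@H]2CO)cc1OC | target

## Step count and risks

Total steps: 7. Longest linear sequence: 7 (1 → 16); compounds 2, 5 and 11 are purchased.

**Step 7 (cyclisation).** The cation can instead close onto the electron-rich dimethoxybenzyl ring (aryltetralin), give some 2,3-cis epimer, or ionise sluggishly. The fallback is an SN2 closure that keeps the carbinol C–O bond; it sets out from 13 and rejoins the route at 16. The carbinol epimers of 13 are separated by chromatography and the (R)-carbinol epimer F1 is silylated (TBSOTf, 2,6-lutidine) to the TBS ether F2. LiAlH4 gives the silyloxy diol F3, and MsCl/Et3N gives the bis-mesylate F4. TBAF in THF frees the benzylic alkoxide, which closes 5-exo-tet on the CH2OMs of the benzyl-bearing carbon (4-exo closure on the other mesylate is far slower) to give the tetrahydrofuran mesylate F5 with the carbinol configuration retained as 2R. CsOAc in DMF at 80 °C gives the acetate F6, and K2CO3/MeOH gives 16.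

**Step 5 (aldol).** The addition is reversible, so retro-aldol on warming, incomplete conversion or dehydration can erode the yield. The fallback sets out from 10 and rejoins at 13. Crossed Claisen C-acylation of the lactone enolate (LiHMDS 2.2 equiv, THF, −78 °C, then 3,4,5-trimethoxybenzoyl chloride) gives the trans α-aroyl lactone F7 irreversibly, because the product is held as its enolate. NaBH4 in MeOH at −20 °C then reduces the ketone to 13 as the same epimer mixture.

**Step 6 (LiAlH4 reduction).** The aluminium alkoxide of the β-hydroxy lactone can fragment by retro-aldol before the lactone is reduced. The fallback sets out from 13 and rejoins at 14. TESCl/imidazole in DMF gives the triethylsilyl ether F8, which cannot undergo retro-aldol; LiAlH4 then gives the silyloxy diol F9, and TBAF removes the silyl group to give 14.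

## Further compounds

F1 | step 7 | (3R,4S)-4-(3,4-dimethoxybenzyl)-3-[(R)-hydroxy(3,4,5-trimethoxyphenyl)methyl]dihydrofuran-2(3H)-one | COc1ccc(C[C@@H]2COC(=O)[C@H]2[C@@H](O)c2cc(OC)c(OC)c(OC)c2)cc1OC
F2 | step 7 | (3R,4S)-3-[(R)-(tert-butyldimethylsilyloxy)(3,4,5-trimethoxyphenyl)methyl]-4-(3,4-dimethoxybenzyl)dihydrofuran-2(3H)-one | COc1ccc(C[C@@H]2COC(=O)[C@H]2[C@@H](O[Si](C)(C)C(C)(C)C)c2cc(OC)c(OC)c(OC)c2)cc1OC
F3 | step 7 | (2S,3S)-2-[(R)-(tert-butyldimethylsilyloxy)(3,4,5-trimethoxyphenyl)methyl]-3-(3,4-dimethoxybenzyl)butane-1,4-diol | COc1ccc(C[C@H](CO)[C@@H](CO)[C@@H](O[Si](C)(C)C(C)(C)C)c2cc(OC)c(OC)c(OC)c2)cc1OC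
F4 | step 7 | (2S,3S)-2-[(R)-(tert-butyldimethylsilyloxy)(3,4,5-trimethoxyphenyl)methyl]-3-(3,4-dimethoxybenzyl)butane-1,4-diyl dimethanesulfonate | COc1ccc(C[C@H](COS(C)(=O)=O)[C@@H](COS(C)(=O)=O)[C@@H](O[Si](C)(C)C(C)(C)C)c2cc(OC)c(OC)c(OC)c2)cc1OC
F5 | step 7 | [(2R,3S,4S)-4-(3,4-dimethoxybenzyl)-2-(3,4,5-trimethoxyphenyl)tetrahydrofuran-3-yl]methyl methanesulfonate | COc1ccc(C[C@@H]2CO[C@@H](c3cc(OC)c(OC)c(OC)c3)[C@@H]2COS(C)(=O)=O)cc1OC
F6 | step 7 | [(2R,3S,4S)-4-(3,4-dimethoxybenzyl)-2-(3,4,5-trimethoxyphenyl)tetrahydrofuran-3-yl]methyl acetate | COc1ccc(C[C@@H]2CO[C@@H](c3cc(OC)c(OC)c(OC)c3)[C@@H]2COC(C)=O)cc1OC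
F7 | step 5 | (3R,4S)-4-(3,4-dimethoxybenzyl)-3-(3,4,5-trimethoxybenzoyl)dihydrofuran-2(3H)-one | COc1ccc(C[C@@H]2COC(=O)[C@H]2C(=O)c2cc(OC)c(OC)c(OC)c2)cc1OC
F8 | step 6 | (3R,4S)-4-(3,4-dimethoxybenzyl)-3-[(triethylsilyloxy)(3,4,5-trimethoxyphenyl)methyl]dihydrofuran-2(3H)-one (both carbinol epimers) | COc1ccc(C[C@@H]2COC(=O)[C@H]2C(O[Si](CC)(CC)CC)c2cc(OC)c(OC)c(OC)c2)cc1OC
F9 | step 6 | (2S,3S)-2-(3,4-dimethoxybenzyl)-3-[(triethylsilyloxy)(3,4,5-trimethoxyphenyl)methyl]butane-1,4-diol (both carbinol epimers) | COc1ccc(C[C@H](CO)[C@@H](CO)C(O[Si](CC)(CC)CC)c2cc(OC)c(OC)c(OC)c2)cc1OC
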